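**Plan**
- Retrosynthetic cuts, in order: the lactone C2–O bond and both epoxides (one peracid step on a Δ2,Δ12-dienoic acid); C18–C20 (carbonylation); C2=C3 (ring A, alkyne–carbonyl metathesis); the C12=C13 olefin (Julia elimination); C6–C14 (ring C); C5–C10 (Sakurai); C4–C9 and C7–C8 (Diels–Alder).
- Forward order: ring B by Diels–Alder → spiro-lactone (temporary ring that holds C17–O and C2) → allylsilane → Sakurai (C5 chain and exocyclic C6=CH2) → 1-sulfonylvinyl carbinol → ring C → Julia → ring A → acrylic acid → bis-epoxidation with lactonisation.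
- Enabling feature: C6 is the methyl-bearing quaternary carbon shared by the six- and seven-membered rings, so it is the Markovnikov radical of a C6=CH2 olefin (the transferred H ends in the angular methyl). C14 is an unsubstituted CH2 next to C13, so a 1-sulfonylvinyl terminus can accept that radical 7-endo and later give C12=C13.
- Stereochemistry: absolute configuration from the catalyst-controlled Diels–Alder (C9, C4); C5 anti to the C4 substituent (Sakurai); C6 in the radical closure (chair-like, trans fusion, axial methyl); 12,13-epoxide anti to the C6 methyl; C2/C3 from α-epoxidation anti to C17 and invertive opening by the carboxyl.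

Key step: step 10

Remark on locants: C1–C20 follow the cyathane skeleton of the target (ring A C1–C4, C9; ring B C4–C9; ring C C5, C6, C10–C14; C15, C16 = methyls on C12, C6; C17 = CH2O on C9; C18–C20 = methylene-lactone carbons); β is the face of C17, α the opposite face.
Assumption: the (S)-oxazaborolidinium is taken to give the enantiomer drawn for 9; if the sense of induction is opposite, its commercial enantiomer is used and nothing else changes.

**Step 1**
Reactants: 1 but-2-yn-1-ol; 2 1-(triphenyl-λ5-phosphanylidene)propan-2-one
Product: 4 (E)-hept-3-en-5-yn-2-one, via but-2-ynal 3 (not isolated)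
Conditions: activated MnO2 (10 equiv), CH2Cl2, rt
Reagents that add atoms: none
Why: Tandem oxidation–Wittig olefination: MnO2 oxidises the propargylic alcohol and the volatile ynal is trapped at once by the stabilised ylide, which should give the E-enone.

**Step 2**
Reactants: 4 (E)-hept-3-en-5-yn-2-one
Product: 5 (E)-(hepta-1,3-dien-5-yn-2-yloxy)triisopropylsilane
Conditions: TIPSOTf, Et3N, CH2Cl2, 0 °C
Reagents that add atoms: triisopropylsilyl trifluoromethanesulfonate, CC(C)[Si](C(C)C)(C(C)C)OS(=O)(=O)C(F)(F)F
Why: Soft enolisation and O-silylation of the only enolisable position (the methyl ketone) should give the 2-silyloxy-1,3-diene with the E olefin untouched.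

**Step 3**
Reactants: 6 methyl 4-oxobutanoate; 7 formaldehyde
Product: 8 methyl 3-formylbut-3-enoate
Conditions: 37% aq. CH2O, pyrrolidine (10 mol%), propionic acid (10 mol%), i-PrOH, 45 °C
Reagents that add atoms: none
Why: Amine-catalysed α-methylenation of an aldehyde (Mannich condensation through the enamine, then β-elimination of the amine).

**Step 4**
Reactants: 5 (E)-(hepta-1,3-dien-5-yn-2-yloxy)triisopropylsilane; 8 methyl 3-formylbut-3-enoate
Product: 9 Diels–Alder adduct, methyl 2-[1-formyl-2-(prop-1-ynyl)-4-(triisopropylsilyloxy)cyclohex-3-en-1-yl]acetate with CHO (C17, β) cis to the propynyl group on C4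
Conditions: (S)-o-tolyl-CBS oxazaborolidine (20 mol%), Tf2NH (16 mol%), CH2Cl2, −78 → −40 °C
Reagents that add atoms: none
Why: Enantioselective Diels–Alder reaction of a 2-substituted acrolein under chiral oxazaborolidinium catalysis: the silyl enol ether terminus C7 bonds to C8 and C4 to C9, the endo-formyl transition state puts CHO cis to the E-propynyl group, and the catalyst fixes the absolute configuration of C9 and C4.

**Step 5**
Reactants: 9 Diels–Alder adduct
Product: 11 spiro-γ-lactone (C17H2–O–C2(=O)–C1H2 spiro at C9; C5=C6 silyl enol ether; propynyl on C4 cis to C17), via hydroxy ester 10 (not isolated)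
Conditions: NaBH4, MeOH–THF, −20 °C → rt
Reagents that add atoms: none
Why: Chemoselective reduction of the neopentyl aldehyde; the alkoxide closes onto the γ-ester (5-exo-trig acyl substitution, helped by the quaternary centre) to a temporary lactone that masks C17–OH and keeps C2 as an acyl carbon.

**Step 6**
Reactants: 11 spiro-γ-lactone
Product: 12 enol triflate (C5=C6–OTf) of the spiro-lactone
Conditions: CsF, PhNTf2, DME, rt → 40 °C
Reagents that add atoms: N-phenylbis(trifluoromethanesulfonimide), O=S(=O)(N(c1ccccc1)S(=O)(=O)C(F)(F)F)C(F)(F)F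
Why: Fluoride cleaves the silyl enol ether to the regiodefined enolate, which is O-sulfonylated, so the C5=C6 position fixed in the cycloaddition is kept.

**Step 7**
Reactants: 12 enol triflate; 13 (trimethylsilyl)methylmagnesium chloride
Product: 15 allylsilane (C6–CH2SiMe3, C5=C6), via (trimethylsilyl)methylzinc chloride 14 (not isolated)
Conditions: 13, ZnCl2, THF, 0 °C; then 12, Pd(PPh3)4 (5 mol%), THF, 50 °C
Reagents that add atoms: none
Why: Negishi coupling of the enol triflate with the lactone-tolerant (silylmethyl)zinc reagent should give the allylsilane, a latent exocyclic methylene at C6.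

**Step 8**
Reactants: 15 allylsilane; 16 but-3-en-2-one
Product: 17 methyl ketone (3-oxobutyl chain on C5, α, trans to the C4 propynyl group; exocyclic C6=CH2)
Conditions: 16 (2 equiv), TiCl4 (1.1 equiv), CH2Cl2, −78 °C
Reagents that add atoms: none
Why: Hosomi–Sakurai conjugate addition: the allylsilane attacks the activated enone through C5 (SE2′), which installs the chain and moves the double bond to exocyclic C6=CH2; C5 is set by attack anti to the neighbouring C4 alkynyl group and to the 1,3-related axial C17 methylene.

**Step 9**
Reactants: 17 methyl ketone; 18 phenyl vinyl sulfone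
Product: 20 1-sulfonylvinyl carbinol (C12 tertiary alcohol, both epimers, bearing C13(SO2Ph)=C14H2), via 1-lithio-1-(phenylsulfonyl)ethene 19 (not isolated)
Conditions: 18, MeLi, THF, −95 °C; then 17, −95 → −78 °C; aq. NH4Cl
Reagents that add atoms: none
Why: α-Lithiated phenyl vinyl sulfone adds 1,2 to the methyl ketone (far more electrophilic than the lactone); the C12 epimers are carried on together because C12 becomes sp2 in step 12.

**Step 10**
Reactants: 20 1-sulfonylvinyl carbinol
Product: 21 ring B/C sulfone (trans-fused cycloheptane; C6 methyl α, axial; SO2Ph on C13; OH on C12; mixture at C12 and C13)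
Conditions: Fe(acac)3 (30 mol%), PhSiH3 (2.5 equiv), EtOH–(CH2OH)2 (5:1), 0.01 M, 60 °C
Reagents that add atoms: none
Why: An iron hydride formed from Fe(acac)3 and PhSiH3 transfers a hydrogen atom to the CH2 terminus of the 1,1-disubstituted C6=CH2 olefin (Markovnikov), which creates the angular methyl and a tertiary C6 radical; this radical adds to the unsubstituted terminus C14 of the electron-poor 1-sulfonylvinyl group, and the α-sulfonyl radical at C13 is reduced and protonated. The closest known reaction type is the iron-mediated reductive olefin coupling (hydrogen-atom-transfer-initiated Giese addition) in its intramolecular form, with radical polyene cyclisations as the stereochemical model. Ring C closes in the 7-endo-trig mode, because the 6-exo alternative would attack the hindered, sulfonyl-bearing C13 against the polarity of the acceptor and give a primary radical. The new stereocentre C6 should be controlled by the ring B chair that carries the C4 alkynyl group and the C5 chain equatorially: the tether reaches the radical through a chair-like transition state that forms the new bond equatorially and leaves the methyl axial (trans 6/7 fusion, methyl anti to C17), whereas the axial approach would put the tether in 1,3-diaxial contact with H-4 and H-8; the second new centre, C13, is uncontrolled and irrelevant since it becomes sp2 in step 12. The step needs chemoselectivity among the π-systems: only the electron-rich 1,1-disubstituted olefin accepts the hydrogen atom, while the vinyl sulfone, the internal alkyne and the lactone are inert to the hydride, and high dilution suppresses intermolecular addition.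

**Step 11**
Reactants: 21 ring B/C sulfone
Product: 22 tertiary C12 acetate of 21
Conditions: Ac2O, DMAP, pyridine, 50 °C
Reagents that add atoms: acetic anhydride, CC(=O)OC(C)=O
Why: DMAP-catalysed acylation turns the tertiary C12 hydroxyl into the leaving group needed for the Julia elimination.

**Step 12**
Reactants: 22 tertiary acetate
Product: 23 cycloheptene (C12=C13; spiro-lactone; C4 propynyl)
Conditions: 6% Na(Hg), Na2HPO4, MeOH–THF, −20 °C
Reagents that add atoms: none
Why: Julia–Lythgoe reductive elimination of the β-acetoxy sulfone places the double bond regiospecifically between C12 and C13 (necessarily cis in the seven-membered ring), and all diastereomers converge.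

**Step 13**
Reactants: 23 cycloheptene lactone
Product: 24 lactol (C2 hemiacetal, anomer mixture)
Conditions: DIBAL-H (1.1 equiv), CH2Cl2, −78 °C; Rochelle salt
Reagents that add atoms: none
Why: Partial reduction of the γ-lactone stops at the lactol (stable aluminium acetal at −78 °C), which unmasks C2 at the aldehyde level; olefin and alkyne are inert.

**Step 14**
Reactants: 24 lactol
Product: 25 hydroxy enone (ring A cyclopentene C2=C3 with acetyl C18/C19 on C3; free C17–OH; trans-fused at C4–C9)
Conditions: BF3·OEt2 (20 mol%), CH2Cl2, −40 → 0 °C; aq. NaHCO3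
Reagents that add atoms: none
Why: Lewis-acid alkyne–carbonyl metathesis of a 5-alkynal delivered by its lactol: the activated C2 carbonyl is attacked by alkyne carbon C3 (5-exo-dig), the vinyl cation closes to an oxete and cycloreversion gives the C2=C3 olefin and the C18 methyl ketone, which closes ring A trans-fused because C1 and C3 already sit trans-diequatorial on ring B, and sets C17–OH free.

**Step 15**
Reactants: 25 hydroxy enone
Product: 26 acetoxy enone (C17 acetate)
Conditions: Ac2O, pyridine, DMAP (cat.), CH2Cl2, rt
Reagents that add atoms: acetic anhydride, CC(=O)OC(C)=O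
Why: Acetylation of the primary neopentyl alcohol installs the C17 acetate of the target.

**Step 16**
Reactants: 26 acetoxy enone
Product: 27 dienyl triflate (C18(OTf)=C19H2 on C3)
Conditions: KHMDS, PhNTf2, THF, −78 °C
Reagents that add atoms: N-phenylbis(trifluoromethanesulfonimide), O=S(=O)(N(c1ccccc1)S(=O)(=O)C(F)(F)F)C(F)(F)F
Why: Kinetic deprotonation of the enone at the α′-methyl group (C19) and O-triflation of the cross-conjugated dienolate should give the 2-triflyloxy-diene; the acetate α-protons and H-4 are far less acidic at this temperature.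

**Step 17**
Reactants: 27 dienyl triflate
Product: 28 dienoic acid (C2=C3–C18(=C19H2)–C20O2H)
Conditions: Pd(OAc)2 (5 mol%), dppf (10 mol%), CO (1 atm), KOAc, DMF–H2O, 50 °C
Reagents that add atoms: carbon monoxide, [C-]#[O+]; water, O
Why: Palladium-catalysed hydroxycarbonylation of the alkenyl triflate (oxidative addition, CO insertion, acyl transfer to acetate and water) should give the 2-substituted acrylic acid without touching the acetate.

**Step 18**
Reactants: 28 dienoic acid
Product: 31 target CNP0404717.1, via 12,13-epoxy dienoic acid 29 (not isolated), via bis-epoxy acid 30 (not isolated)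
Conditions: mCPBA (2.5 equiv), CH2Cl2, 0 °C → rt
Reagents that add atoms: 3-chloroperbenzoic acid, OOC(=O)c1cccc(Cl)c1
Why: Prilezhaev epoxidation of both trisubstituted olefins followed by neighbouring-group opening: the C12=C13 epoxide should form anti to the axial C16 methyl (β), the C2=C3 epoxide on the α face anti to the axial C17 group, and the carboxylic acid then opens it at C2 with inversion (β,γ-epoxy acid to β-hydroxy-γ-lactone), which gives the cis-fused lactone with C2–O β and C3–OH α; the electron-poor acrylate olefin is not epoxidised.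

**Compound list**
1 | but-2-yn-1-ol | CC#CCO | starting material
2 | 1-(triphenyl-λ5-phosphanylidene)propan-2-one | CC(=O)C=P(c1ccccc1)(c1ccccc1)c1ccccc1 | starting material
3 | but-2-ynal | CC#CC=O | intermediate
4 | (E)-hept-3-en-5-yn-2-one | CC#C/C=C/C(C)=O | intermediate
5 | (E)-(hepta-1,3-dien-5-yn-2-yloxy)triisopropylsilane | C=C(O[Si](C(C)C)(C(C)C)C(C)C)/C=C/C#CC | intermediate
6 | methyl 4-oxobutanoate | COC(=O)CCC=O | starting material
7 | formaldehyde | C=O | starting material
8 | methyl 3-formylbut-3-enoate | COC(=O)CC(=C)C=O | intermediate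
9 | Diels–Alder adduct, methyl 2-[1-formyl-2-(prop-1-ynyl)-4-(triisopropylsilyloxy)cyclohex-3-en-1-yl]acetate, CHO cis to propynyl | COC(=O)C[C@]1(C=O)CCC(O[Si](C(C)C)(C(C)C)C(C)C)=C[C@H]1C#CC | intermediate
10 | hydroxy ester (C17 primary alcohol of 9) | COC(=O)C[C@]1(CO)CCC(O[Si](C(C)C)(C(C)C)C(C)C)=C[C@H]1C#CC | intermediate
11 | spiro-γ-lactone with C5=C6 silyl enol ether, propynyl on C4 cis to C17 | O=C1C[C@]2(CO1)CCC(O[Si](C(C)C)(C(C)C)C(C)C)=C[C@H]2C#CC | intermediate
12 | enol triflate (C5=C6–OTf) of the spiro-lactone | O=C1C[C@]2(CO1)CCC(OS(=O)(=O)C(F)(F)F)=C[C@H]2C#CC | intermediate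
13 | (trimethylsilyl)methylmagnesium chloride | C[Si](C)(C)C[Mg]Cl | starting material
14 | (trimethylsilyl)methylzinc chloride | C[Si](C)(C)C[Zn]Cl | intermediate
15 | allylsilane (C6–CH2SiMe3, C5=C6) | O=C1C[C@]2(CO1)CCC(C[Si](C)(C)C)=C[C@H]2C#CC | intermediate
16 | but-3-en-2-one | C=CC(C)=O | starting material
17 | methyl ketone (C5 3-oxobutyl chain trans to C4 propynyl, exocyclic C6=CH2) | O=C1C[C@]2(CO1)CCC(=C)[C@H](CCC(C)=O)[C@H]2C#CC | intermediate
18 | phenyl vinyl sulfone | C=CS(=O)(=O)c1ccccc1 | starting material
19 | 1-lithio-1-(phenylsulfonyl)ethene | [Li]C(=C)S(=O)(=O)c1ccccc1 | intermediate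
20 | 1-sulfonylvinyl carbinol (C12 epimers) | O=C1C[C@]2(CO1)CCC(=C)[C@H](CCC(C)(O)C(=C)S(=O)(=O)c3ccccc3)[C@H]2C#CC | intermediate
21 | ring B/C sulfone, trans-fused, C6 methyl α (C12/C13 mixture) | O=C1C[C@]2(CO1)CC[C@@]3(C)CC(S(=O)(=O)c4ccccc4)C(C)(O)CC[C@@H]3[C@H]2C#CC | intermediate
22 | tertiary C12 acetate of 21 | O=C1C[C@]2(CO1)CC[C@@]3(C)CC(S(=O)(=O)c4ccccc4)C(C)(OC(C)=O)CC[C@@H]3[C@H]2C#CC | intermediate
23 | cycloheptene lactone (C12=C13) | O=C1C[C@]2(CO1)CC[C@@]3(C)CC=C(C)CC[C@@H]3[C@H]2C#CC | intermediate
24 | lactol (anomer mixture at C2) | OC1C[C@]2(CO1)CC[C@@]3(C)CC=C(C)CC[C@@H]3[C@H]2C#CC | intermediate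
25 | hydroxy enone (ring A closed, acetyl on C3, C17–OH) | CC(=O)C1=CC[C@]2(CO)CC[C@@]3(C)CC=C(C)CC[C@@H]3[C@@H]12 | intermediate
26 | acetoxy enone (C17 acetate) | CC(=O)C1=CC[C@]2(COC(C)=O)CC[C@@]3(C)CC=C(C)CC[C@@H]3[C@@H]12 | intermediate
27 | dienyl triflate | C=C(OS(=O)(=O)C(F)(F)F)C1=CC[C@]2(COC(C)=O)CC[C@@]3(C)CC=C(C)CC[C@@H]3[C@@H]12 | intermediate
28 | dienoic acid | C=C(C(=O)O)C1=CC[C@]2(COC(C)=O)CC[C@@]3(C)CC=C(C)CC[C@@H]3[C@@H]12 | intermediate
29 | 12β,13β-epoxy dienoic acid | C=C(C(=O)O)C1=CC[C@]2(COC(C)=O)CC[C@@]3(C)C[C@H]4O[C@@]4(C)CC[C@@H]3[C@@H]12 | intermediate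
30 | 2α,3α:12β,13β-bis-epoxy acid | C=C(C(=O)O)[C@@]12O[C@@H]1C[C@]3(COC(C)=O)CC[C@@]4(C)C[C@H]5O[C@@]5(C)CC[C@@H]4[C@H]32 | intermediate
31 | CNP0404717.1 | C=C1C(=O)O[C@H]2C[C@]3(COC(C)=O)CC[C@@]4(C)C[C@H]5O[C@@]5(C)CC[C@@H]4[C@H]3[C@@]12O | target

**Totals and risks**
Total step count: 18. Longest linear sequence: 17 steps (steps 1, 2 and 4–18).

Steps most likely to fail:

Step 10. Direct reduction of the tertiary radical or return of the hydrogen atom (olefin migration) may outrun the slow 7-endo addition, and facial selectivity at C6 may be incomplete in the conformationally mobile monocycle. The fallback sets out from 20 and generates the same radical irreversibly in a chain process instead of by reversible metal-hydride transfer. Markovnikov addition of HBr (CH2Cl2, −78 °C) to the exocyclic olefin should give the tertiary bromide F1. Slow addition of Bu3SnH with AIBN (benzene, 80 °C, or Et3B/air at −20 °C to sharpen facial selectivity) keeps the hydride concentration low, so that the 7-endo closure onto the vinyl sulfone can compete. The route is rejoined at 21.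

Step 14. The lactol may ionise to a cyclic oxocarbenium ion that is poorly aligned with the alkyne, or the free C17 hydroxyl may capture the vinyl cation, so that ring A closure stalls or is diverted. The fallback sets out from 24 and frees a true aldehyde with C17 already acylated. Propane-1,3-dithiol and BF3·OEt2 open the lactol to the hydroxy dithiane F2. Ac2O/pyridine gives the acetoxy dithiane F3, and MeI/CaCO3 in aqueous MeCN unmasks the acetoxy aldehyde F4. This undergoes the standard acid-catalysed alkyne–aldehyde metathesis (AgSbF6 cat., 1,2-dichloroethane) and rejoins the route at 26.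

Step 18. The allylic C2–C3 epoxide (or the 12,13-epoxide) may open or rearrange under acid before the geometrically demanding 5-endo lactonisation, and either epoxidation may show imperfect facial selectivity. The fallback sets out from 28 and avoids the vinyl epoxide. One equivalent of buffered mCPBA at 0 °C epoxidises only the isolated C12=C13 olefin, and 29 is isolated. OsO4 (cat.)/NMO then dihydroxylates C2=C3 from the α face to the 2α,3α-diol acid F5. Mitsunobu lactonisation (PPh3, DIAD, THF) closes the lactone with inversion at C2 and arrives at 31.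

**Further compounds**
F1 | step 10 | tertiary C6 bromide of 20 | O=C1C[C@]2(CO1)CCC(C)(Br)[C@H](CCC(C)(O)C(=C)S(=O)(=O)c3ccccc3)[C@H]2C#CC
F2 | step 14 | hydroxy dithiane (C2 as 1,3-dithian-2-yl, C17–OH) | OC[C@@]1(CC2SCCCS2)CC[C@@]3(C)CC=C(C)CC[C@@H]3[C@H]1C#CC
F3 | step 14 | acetoxy dithiane | CC(=O)OC[C@@]1(CC2SCCCS2)CC[C@@]3(C)CC=C(C)CC[C@@H]3[C@H]1C#CC
F4 | step 14 | acetoxy aldehyde (C2 aldehyde, C17 acetate, C4 propynyl) | CC(=O)OC[C@@]1(CC=O)CC[C@@]3(C)CC=C(C)CC[C@@H]3[C@H]1C#CC
F5 | step 18 | 2α,3α-dihydroxy-12β,13β-epoxy acid | C=C(C(=O)O)[C@@]1(O)[C@H](O)C[C@]2(COC(C)=O)CC[C@@]3(C)C[C@H]4O[C@@]4(C)CC[C@@H]3[C@H]21
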